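**Strategy.** Ring B is closed last by forming the C7–C8 bond in a Lewis-acid-mediated type 1 intramolecular carbonyl-ene reaction. The step exploits the homoallylic pattern of ring B, C8(=O)–C7–C11(=C12)C13: a prenyl group on C5 (C6–C7=C11) attacks an α-acyloxy aldehyde (C8) on C10 and delivers, in one operation, the ring, the isopropenyl group by allylic transposition and the C7 stereocentre; oxidation then gives the ketone. The precursor is a monocyclic ring A aldehyde already carrying both senecioates. Its four contiguous stereocentres (C3, C4, C5, C10) arise from one catalytic enantioselective Diels–Alder reaction of a 1-silyl diene (silicon as masked C3 hydroxyl) with tiglic aldehyde.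

Key step: step 12

Numbering: eremophilane numbering is used for atom labels (ring A = C1–C5 and C10; ring B = C5–C10; C14 and C15 are the methyls on C5 and C4; C11–C13 form the isopropenyl group on C7; C8 is the ketone; C3 and C9 carry the esters).

Assumption: the (R)-configured oxazaborolidinium catalyst of step 3 is taken to expose the enal face that leads to 5, by analogy with other 2-substituted enals; if the opposite sense is found, its enantiomer is used.

Step 1
Reactants: 1 (2E)-pent-2-en-4-yn-1-ol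
Product: 2 tert-butyl[(2E)-pent-2-en-4-yn-1-yloxy]diphenylsilane
Conditions: t-BuPh2SiCl, imidazole, DMF, 0 → 23 °C
Reagents that add atoms: tert-butyl(chloro)diphenylsilane, CC(C)(C)[Si](Cl)(c1ccccc1)c1ccccc1
Why: Imidazole-promoted O-silylation of the primary alcohol gives a robust silyl ether that should survive the Lewis acid, hydrogenation, aqueous acid and ylide conditions up to step 7.

Step 2
Reactants: 2 tert-butyl[(2E)-pent-2-en-4-yn-1-yloxy]diphenylsilane
Product: 3 benzyl[(1E,3E)-5-{[tert-butyl(diphenyl)silyl]oxy}penta-1,3-dien-1-yl]dimethylsilane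
Conditions: BnMe2SiH, Pt2[(CH2=CHSiMe2)2O]3 (zerovalent platinum, 0.5 mol %), P(t-Bu)3 (1 mol %), THF, 23 °C
Reagents that add atoms: benzyl(dimethyl)silane, C[SiH](C)Cc1ccccc1
Why: Platinum-catalysed syn hydrosilylation of the terminal alkyne should place silicon on the terminal carbon (the bulky phosphine enforces β-(E) selectivity) and leave the conjugated alkene untouched, giving the (E,E)-1-silyl diene.

Step 3
Reactants: 3 benzyl[(1E,3E)-5-{[tert-butyl(diphenyl)silyl]oxy}penta-1,3-dien-1-yl]dimethylsilane; 4 (2E)-2-methylbut-2-enal (tiglic aldehyde)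
Product: 5 (1S,2S,5R,6R)-5-[benzyl(dimethyl)silyl]-2-({[tert-butyl(diphenyl)silyl]oxy}methyl)-1,6-dimethylcyclohex-3-ene-1-carbaldehyde
Conditions: (R)-3,3-diphenyl-1-(2-methylphenyl)tetrahydro-1H,3H-pyrrolo[1,2-c][1,3,2]oxazaborole·HN(SO2CF3)2 (20 mol %), CH2Cl2, −78 → −20 °C
Reagents that add atoms: none
Why: In this catalytic enantioselective Diels–Alder reaction of an α-substituted enal activated as a chiral oxazaborolidinium complex, the enal β-carbon should bond to the silicon-bearing diene terminus (β-silyl and alkyl stabilisation of the developing allyl cation, silicon kept away from the quaternary centre), the endo (CHO) transition state places CHO cis to both outside diene substituents, the E geometry of 4 keeps the two methyls cis, and the catalyst shields one enal face, so that C3, C4, C5 and C10 are set together.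

Step 4
Reactants: 5 (1S,2S,5R,6R)-5-[benzyl(dimethyl)silyl]-2-({[tert-butyl(diphenyl)silyl]oxy}methyl)-1,6-dimethylcyclohex-3-ene-1-carbaldehyde
Product: 6 (1S,2R,3R,6S)-3-[benzyl(dimethyl)silyl]-6-({[tert-butyl(diphenyl)silyl]oxy}methyl)-1,2-dimethylcyclohexane-1-carbaldehyde
Conditions: H2 (1 atm), Pd/C (10 wt % Pd), EtOAc, 23 °C
Reagents that add atoms: none
Why: Heterogeneous hydrogenation should saturate the only C=C bond (C1=C2) while the neopentyl aldehyde, the benzyl–silicon bond and the silyl ether are inert at 1 atm; no stereocentre is touched.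

Step 5
Reactants: 6 (1S,2R,3R,6S)-3-[benzyl(dimethyl)silyl]-6-({[tert-butyl(diphenyl)silyl]oxy}methyl)-1,2-dimethylcyclohexane-1-carbaldehyde
Product: 8 2-[(1S,2R,3R,6S)-3-[benzyl(dimethyl)silyl]-6-({[tert-butyl(diphenyl)silyl]oxy}methyl)-1,2-dimethylcyclohexyl]acetaldehyde, via methyl enol ether 7 (not isolated)
Conditions: Ph3P(CH2OMe)Cl, KN(SiMe3)2, THF, 0 → 23 °C; then 2 M HCl, THF, 23 °C
Reagents that add atoms: (methoxymethyl)triphenylphosphonium chloride, COC[P+](c1ccccc1)(c1ccccc1)c1ccccc1.[Cl-]; water, O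
Why: Wittig methoxymethylenation of the non-enolisable aldehyde followed by enol ether hydrolysis is the standard one-carbon homologation and should turn C6 into the required CH2 while creating the C7 aldehyde.

Step 6
Reactants: 8 2-[(1S,2R,3R,6S)-3-[benzyl(dimethyl)silyl]-6-({[tert-butyl(diphenyl)silyl]oxy}methyl)-1,2-dimethylcyclohexyl]acetaldehyde
Product: 9 benzyl[(1R,2R,3S,4S)-4-({[tert-butyl(diphenyl)silyl]oxy}methyl)-2,3-dimethyl-3-(3-methylbut-2-en-1-yl)cyclohexyl]dimethylsilane
Conditions: i-PrPPh3I, n-BuLi, THF, 0 °C; then 8, −78 → 23 °C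
Reagents that add atoms: isopropyltriphenylphosphonium iodide, CC(C)[P+](c1ccccc1)(c1ccccc1)c1ccccc1.[I-]
Why: Wittig olefination with the non-stabilised isopropylidene ylide should convert the unhindered aldehyde into the trisubstituted alkene of the prenyl group (C6–C7=C11); the symmetrical ylide raises no geometry question.

Step 7
Reactants: 9 benzyl[(1R,2R,3S,4S)-4-({[tert-butyl(diphenyl)silyl]oxy}methyl)-2,3-dimethyl-3-(3-methylbut-2-en-1-yl)cyclohexyl]dimethylsilane
Product: 11 (1R,2R,3S,4S)-4-(hydroxymethyl)-2,3-dimethyl-3-(3-methylbut-2-en-1-yl)cyclohexan-1-ol, via silanol 10 (not isolated)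
Conditions: Bu4NF (3 equiv), THF, 0 → 23 °C; then KHCO3, 30% H2O2, MeOH/THF, 40 °C
Reagents that add atoms: hydrogen peroxide, OO
Why: In this Tamao–Fleming oxidation fluoride should cleave the benzyl–silicon bond (and the silyl ether) and peroxide then oxidise the C3–Si bond with retention, unveiling the 3α-hydroxyl; the isolated trisubstituted alkene is inert to basic peroxide.

Step 8
Reactants: 11 (1R,2R,3S,4S)-4-(hydroxymethyl)-2,3-dimethyl-3-(3-methylbut-2-en-1-yl)cyclohexan-1-ol
Product: 12 (1S,2R,3R,4R)-4-hydroxy-2,3-dimethyl-2-(3-methylbut-2-en-1-yl)cyclohexane-1-carbaldehyde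
Conditions: TEMPO (10 mol %), PhI(OAc)2, CH2Cl2, 23 °C
Reagents that add atoms: none
Why: The oxoammonium oxidation should take the primary alcohol selectively over the hindered secondary one under nearly neutral conditions that spare the C10 stereocentre next to the new aldehyde (C9).

Step 9
Reactants: 12 (1S,2R,3R,4R)-4-hydroxy-2,3-dimethyl-2-(3-methylbut-2-en-1-yl)cyclohexane-1-carbaldehyde
Product: 13 (1R,2R,3R,4S)-4-[(R)-1,3-dithian-2-yl(hydroxy)methyl]-2,3-dimethyl-3-(3-methylbut-2-en-1-yl)cyclohexan-1-ol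
Conditions: 1,3-dithiane, n-BuLi, THF, −30 °C; then 12, −78 → −40 °C; aq. NH4Cl
Reagents that add atoms: 1,3-dithiane, C1CSCSC1
Why: Addition of the dithiane formyl-anion equivalent (umpolung) to the α-branched aldehyde should follow the Felkin–Anh model with the quaternary C5 anti to the nucleophile, which sets the 9R carbinol and brings in C8 at the aldehyde oxidation level; the first equivalent of base only deprotonates the C3 hydroxyl.

Step 10
Reactants: 13 (1R,2R,3R,4S)-4-[(R)-1,3-dithian-2-yl(hydroxy)methyl]-2,3-dimethyl-3-(3-methylbut-2-en-1-yl)cyclohexan-1-ol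
Product: 14 (R)-1,3-dithian-2-yl[(1S,2R,3R,4R)-2,3-dimethyl-2-(3-methylbut-2-en-1-yl)-4-(3-methylbut-2-enoyloxy)cyclohexyl]methyl 3-methylbut-2-enoate
Conditions: 3-methylbut-2-enoyl chloride, pyridine, DMAP (cat.), CH2Cl2, 0 → 23 °C
Reagents that add atoms: 3-methylbut-2-enoyl chloride, CC(C)=CC(Cl)=O
Why: DMAP-catalysed acylation should esterify both secondary hydroxyls in one operation, the weak base pyridine avoiding the vinylketene pathway that would give deconjugated esters.

Step 11
Reactants: 14 (R)-1,3-dithian-2-yl[(1S,2R,3R,4R)-2,3-dimethyl-2-(3-methylbut-2-en-1-yl)-4-(3-methylbut-2-enoyloxy)cyclohexyl]methyl 3-methylbut-2-enoate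
Product: 15 (1R)-1-[(1S,2R,3R,4R)-2,3-dimethyl-2-(3-methylbut-2-en-1-yl)-4-(3-methylbut-2-enoyloxy)cyclohexyl]-2-oxoethyl 3-methylbut-2-enoate
Conditions: PhI(OCOCF3)2, NaHCO3, MeCN/H2O (9:1), 0 °C
Reagents that add atoms: water, O
Why: Oxidative hydrolysis of the dithioacetal with the hypervalent iodine reagent is fast at 0 °C under buffered conditions, so the isolated alkene and the C9 stereocentre of the new α-acyloxy aldehyde should be preserved.

Step 12
Reactants: 15 (1R)-1-[(1S,2R,3R,4R)-2,3-dimethyl-2-(3-methylbut-2-en-1-yl)-4-(3-methylbut-2-enoyloxy)cyclohexyl]-2-oxoethyl 3-methylbut-2-enoate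
Product: 16 (1R,2R,3R,4aR,5R,6R,8aS)-2-hydroxy-4a,5-dimethyl-3-(prop-1-en-2-yl)decahydronaphthalene-1,6-diyl bis(3-methylbut-2-enoate) (8α-hydroxy-10βH-eremophil-11-ene-3α,9β-diyl bis-senecioate)
Conditions: Me2AlCl (2.5 equiv), CH2Cl2, −78 → −40 °C; 1 M HCl quench at 0 °C
Reagents that add atoms: none
Why: Me2AlCl activates the C8 aldehyde, which is attacked by C7 of the prenyl alkene while a hydrogen of a C11 methyl passes to oxygen through a cyclic six-centre array, so that the C7–C8 bond, the C11=C12 double bond and the aluminium alkoxide arise together (concerted, asynchronous type 1 intramolecular carbonyl-ene reaction, made irreversible by methane loss from the alkoxide–aluminium complex). The closest known reaction type is the Lewis-acid cyclisation of citronellal and its 2-substituted analogues to isopulegols. Ring B is closed in the 6-exo mode with respect to both the C7=C11 alkene and the C8=O group, through a chair transition state fused cis to ring A. C7 is set by that chair, in which the reacting alkene, the C9 ester and the C5 methyl are equatorial and only the C5–C4 bond is axial, so the isopropenyl group should emerge cis to the C5 methyl and the C9 ester (7R); C8 is set by the equatorial O–Al group (8R) and is erased in step 13, so either C8 epimer converges. The step needs chemoselectivity for the electron-rich trisubstituted alkene over the two conjugated, electron-poor senecioate alkenes, and for ene closure over acyl migration or proton-initiated cation chemistry; the first follows from the low nucleophilicity of the ester alkenes, the second from the proton-scavenging Lewis acid and the low temperature.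

Step 13
Reactants: 16 (1R,2R,3R,4aR,5R,6R,8aS)-2-hydroxy-4a,5-dimethyl-3-(prop-1-en-2-yl)decahydronaphthalene-1,6-diyl bis(3-methylbut-2-enoate)
Product: 17 (1R,3R,4aR,5R,6R,8aS)-4a,5-dimethyl-2-oxo-3-(prop-1-en-2-yl)decahydronaphthalene-1,6-diyl bis(3-methylbut-2-enoate) (3α,9β-bis(senecioyloxy)-10βH-eremophil-11-en-8-one, CNP0264508.1)
Conditions: Dess–Martin periodinane, NaHCO3, CH2Cl2, 0 → 23 °C
Reagents that add atoms: none
Why: Buffered Dess–Martin oxidation should give the β,γ-unsaturated ketone without double-bond migration or acyl shift, and the C7 and C9 substituents are already in their equatorial, thermodynamically preferred positions.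

**Compound list**

1 | (2E)-pent-2-en-4-yn-1-ol | C#C/C=C/CO | starting material
2 | tert-butyl[(2E)-pent-2-en-4-yn-1-yloxy]diphenylsilane | C#C/C=C/CO[Si](c1ccccc1)(c1ccccc1)C(C)(C)C | intermediate
3 | benzyl[(1E,3E)-5-{[tert-butyl(diphenyl)silyl]oxy}penta-1,3-dien-1-yl]dimethylsilane | C[Si](C)(Cc1ccccc1)/C=C/C=C/CO[Si](c1ccccc1)(c1ccccc1)C(C)(C)C | intermediate
4 | (2E)-2-methylbut-2-enal (tiglic aldehyde) | C/C=C(\C)C=O | starting material
5 | (1S,2S,5R,6R)-5-[benzyl(dimethyl)silyl]-2-({[tert-butyl(diphenyl)silyl]oxy}methyl)-1,6-dimethylcyclohex-3-ene-1-carbaldehyde | O=C[C@@]1(C)[C@H](C=C[C@@H]([Si](C)(C)Cc2ccccc2)[C@@H]1C)CO[Si](c1ccccc1)(c1ccccc1)C(C)(C)C | intermediate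
6 | (1S,2R,3R,6S)-3-[benzyl(dimethyl)silyl]-6-({[tert-butyl(diphenyl)silyl]oxy}methyl)-1,2-dimethylcyclohexane-1-carbaldehyde | O=C[C@@]1(C)[C@H](CC[C@@H]([Si](C)(C)Cc2ccccc2)[C@@H]1C)CO[Si](c1ccccc1)(c1ccccc1)C(C)(C)C | intermediate
7 | methyl enol ether of 8 (6 with CH=CH–OMe in place of CHO, E/Z mixture) | COC=C[C@@]1(C)[C@H](CC[C@@H]([Si](C)(C)Cc2ccccc2)[C@@H]1C)CO[Si](c1ccccc1)(c1ccccc1)C(C)(C)C | intermediate (not isolated)
8 | 2-[(1S,2R,3R,6S)-3-[benzyl(dimethyl)silyl]-6-({[tert-butyl(diphenyl)silyl]oxy}methyl)-1,2-dimethylcyclohexyl]acetaldehyde | O=CC[C@@]1(C)[C@H](CC[C@@H]([Si](C)(C)Cc2ccccc2)[C@@H]1C)CO[Si](c1ccccc1)(c1ccccc1)C(C)(C)C | intermediate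
9 | benzyl[(1R,2R,3S,4S)-4-({[tert-butyl(diphenyl)silyl]oxy}methyl)-2,3-dimethyl-3-(3-methylbut-2-en-1-yl)cyclohexyl]dimethylsilane | CC(C)=CC[C@@]1(C)[C@H](CC[C@@H]([Si](C)(C)Cc2ccccc2)[C@@H]1C)CO[Si](c1ccccc1)(c1ccccc1)C(C)(C)C | intermediate
10 | [(1R,2R,3S,4S)-4-(hydroxymethyl)-2,3-dimethyl-3-(3-methylbut-2-en-1-yl)cyclohexyl]dimethylsilanol | CC(C)=CC[C@@]1(C)[C@H](CC[C@@H]([Si](C)(C)O)[C@@H]1C)CO | intermediate (not isolated)
11 | (1R,2R,3S,4S)-4-(hydroxymethyl)-2,3-dimethyl-3-(3-methylbut-2-en-1-yl)cyclohexan-1-ol | CC(C)=CC[C@@]1(C)[C@H](CC[C@@H](O)[C@@H]1C)CO | intermediate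
12 | (1S,2R,3R,4R)-4-hydroxy-2,3-dimethyl-2-(3-methylbut-2-en-1-yl)cyclohexane-1-carbaldehyde | CC(C)=CC[C@@]1(C)[C@H](CC[C@@H](O)[C@@H]1C)C=O | intermediate
13 | (1R,2R,3R,4S)-4-[(R)-1,3-dithian-2-yl(hydroxy)methyl]-2,3-dimethyl-3-(3-methylbut-2-en-1-yl)cyclohexan-1-ol | CC(C)=CC[C@@]1(C)[C@H](CC[C@@H](O)[C@@H]1C)[C@@H](O)C1SCCCS1 | intermediate
14 | (R)-1,3-dithian-2-yl[(1S,2R,3R,4R)-2,3-dimethyl-2-(3-methylbut-2-en-1-yl)-4-(3-methylbut-2-enoyloxy)cyclohexyl]methyl 3-methylbut-2-enoate | CC(C)=CC[C@@]1(C)[C@H](CC[C@@H](OC(=O)C=C(C)C)[C@@H]1C)[C@@H](OC(=O)C=C(C)C)C1SCCCS1 | intermediate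
15 | (1R)-1-[(1S,2R,3R,4R)-2,3-dimethyl-2-(3-methylbut-2-en-1-yl)-4-(3-methylbut-2-enoyloxy)cyclohexyl]-2-oxoethyl 3-methylbut-2-enoate | CC(C)=CC[C@@]1(C)[C@H](CC[C@@H](OC(=O)C=C(C)C)[C@@H]1C)[C@@H](OC(=O)C=C(C)C)C=O | intermediate
16 | (1R,2R,3R,4aR,5R,6R,8aS)-2-hydroxy-4a,5-dimethyl-3-(prop-1-en-2-yl)decahydronaphthalene-1,6-diyl bis(3-methylbut-2-enoate) | C=C(C)[C@H]1C[C@@]2(C)[C@H](CC[C@@H](OC(=O)C=C(C)C)[C@@H]2C)[C@@H](OC(=O)C=C(C)C)[C@@H]1O | intermediate
17 | (1R,3R,4aR,5R,6R,8aS)-4a,5-dimethyl-2-oxo-3-(prop-1-en-2-yl)decahydronaphthalene-1,6-diyl bis(3-methylbut-2-enoate) | C=C(C)[C@H]1C[C@@]2(C)[C@H](CC[C@@H](OC(=O)C=C(C)C)[C@@H]2C)[C@@H](OC(=O)C=C(C)C)C1=O | target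

**Step count and risks**

Total step count: 13. Longest linear sequence: 13 steps (from 1; 4 is bought).

Steps most likely to fail:

1. Step 12 (key step). The Lewis acid may induce 1,2-acyl migration from O9 to the new C8 alkoxide, or the reaction may go stepwise through a C11 cation that captures chloride or loses a proton to the wrong alkene. Fallback, setting out from 15: selenium-catalysed ene-type allylic chlorination of the prenyl group (N-chlorosuccinimide, PhSeCl cat., CH2Cl2) should give the transposed allylic chloride F1. Treatment with CrCl2 (divalent chromium) and catalytic LiI in THF would then effect an intramolecular Nozaki–Hiyama allylation, in which the allylchromium adds through its γ-carbon C7 to the C8 aldehyde. This forms the same C7–C8 bond and the isopropenyl group under non-acidic conditions and comes back to the route at 16 (either C8 epimer is oxidised to 17 in step 13).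

2. Step 3. The hindered diene and the trisubstituted enal may react too slowly, so that an uncatalysed or poorly face-selective cycloaddition, or Lewis-acid allylation of the aldehyde by the allylsilane product, erodes enantiomeric purity or yield. Fallback, setting out from 3 and 4: EtAlCl2-promoted cycloaddition (CH2Cl2, −78 °C) should give the same endo adduct as the racemic aldehyde F2. Condensation with (1S,2S)-N,N'-dimethyl-1,2-diphenylethane-1,2-diamine (molecular sieves, Et2O) would give two diastereomeric imidazolidines, from which the (4S,5S)-imidazolidine F3 of the desired enantiomer is separated by chromatography. Hydrolysis on wet silica or with aqueous oxalic acid comes back to the route at 5.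

3. Step 9. The lithium alkoxide of the free C3 hydroxyl may aggregate with the nucleophile, so that enolisation of the hindered aldehyde (loss of the C10 configuration) and lower Felkin–Anh facial selectivity compete with addition. Fallback, setting out from 11: double silylation (Et3SiCl, imidazole) should give the bis(triethylsilyl) ether F4. Swern oxidation (oxalyl chloride, DMSO, Et3N) is expected to cleave and oxidise only the primary silyl ether, giving the silyl-protected aldehyde F5. 2-Lithio-1,3-dithiane would then add to this alkoxide-free, bulkier substrate to give the silyl-protected dithianyl carbinol F6, and Bu4NF comes back to the route at 13 (steps 8 and 9 are bypassed).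

Further compounds
F1 | step 12 | (1R)-1-[(1S,2R,3R,4R)-2-(2-chloro-3-methylbut-3-en-1-yl)-2,3-dimethyl-4-(3-methylbut-2-enoyloxy)cyclohexyl]-2-oxoethyl 3-methylbut-2-enoate (transposed allylic chloride, both epimers at the chlorine-bearing carbon) | C=C(C)C(Cl)C[C@@]1(C)[C@H](CC[C@@H](OC(=O)C=C(C)C)[C@@H]1C)[C@@H](OC(=O)C=C(C)C)C=O
F2 | step 3 | racemic aldehyde: rac-(1S,2S,5R,6R)-5-[benzyl(dimethyl)silyl]-2-({[tert-butyl(diphenyl)silyl]oxy}methyl)-1,6-dimethylcyclohex-3-ene-1-carbaldehyde (relative configuration shown) | O=C[C@@]1(C)[C@H](C=C[C@@H]([Si](C)(C)Cc2ccccc2)[C@@H]1C)CO[Si](c1ccccc1)(c1ccccc1)C(C)(C)C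
F3 | step 3 | (4S,5S)-2-[(1S,2S,5R,6R)-5-[benzyl(dimethyl)silyl]-2-({[tert-butyl(diphenyl)silyl]oxy}methyl)-1,6-dimethylcyclohex-3-en-1-yl]-1,3-dimethyl-4,5-diphenylimidazolidine | CN3[C@@H](c2ccccc2)[C@@H](N(C)C3[C@@]1(C)[C@H](C=C[C@@H]([Si](C)(C)Cc2ccccc2)[C@@H]1C)CO[Si](c1ccccc1)(c1ccccc1)C(C)(C)C)c2ccccc2
F4 | step 9 | triethyl{[(1S,2S,3R,4R)-2,3-dimethyl-2-(3-methylbut-2-en-1-yl)-4-(triethylsilyloxy)cyclohexyl]methoxy}silane (bis(triethylsilyl) ether of 11) | CC(C)=CC[C@@]1(C)[C@H](CC[C@@H](O[Si](CC)(CC)CC)[C@@H]1C)CO[Si](CC)(CC)CC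
F5 | step 9 | (1S,2R,3R,4R)-2,3-dimethyl-2-(3-methylbut-2-en-1-yl)-4-(triethylsilyloxy)cyclohexane-1-carbaldehyde | CC(C)=CC[C@@]1(C)[C@H](CC[C@@H](O[Si](CC)(CC)CC)[C@@H]1C)C=O
F6 | step 9 | (R)-1,3-dithian-2-yl[(1S,2R,3R,4R)-2,3-dimethyl-2-(3-methylbut-2-en-1-yl)-4-(triethylsilyloxy)cyclohexyl]methanol | CC(C)=CC[C@@]1(C)[C@H](CC[C@@H](O[Si](CC)(CC)CC)[C@@H]1C)[C@@H](O)C1SCCCS1
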